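The green run is the neighbour of the teal flask: it has the same charge, but its readings stop at 16 min and the teal flask is asked at 64 min.

| setting | green | violet | teal |
|---|---|---|---|
| starting material | 0.150 M | 0.150 M | 0.150 M |
| reagent | 0.225 M | 0.110 M | 0.225 M |
| time |  |  | 64 min |

| run | time / min | [target] / M |
|---|---|---|
| green run | 2.0 | 0.0033 |
| green run | 4.0 | 0.0100 |
| green run | 6.0 | 0.0185 |
| green run | 8.0 | 0.0270 |
| green run | 10 | 0.0348 |
| green run | 12 | 0.0431 |
| green run | 14 | 0.0514 |
| green run | 16 | 0.0578 |
| violet run | 2.0 | 0.0017 |
| violet run | 4.0 | 0.0057 |
| violet run | 6.0 | 0.0116 |
| violet run | 8.0 | 0.0177 |
| violet run | 10 | 0.0245 |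
| violet run | 12 | 0.0308 |
| violet run | 14 | 0.0375 |
| violet run | 16 | 0.0429 |

(each reading ± 4 × 10⁻⁴ M)

- apparent order in [reagent] of the starting rate, round the charge of the green run (the rate where two percent of its starting material have turned into target)
- target in the teal run at 64 min, as a share of the starting material charged

- Overall: starting material + reagent -> target.
- Constant volume, constant temperature.
- A reading of a species includes what of it is bound.
- "The second partner" is reagent.
- An order is taken over about fifteen percent of the charge, up and down.

In the green run, between 6.0 min and 14 min, target grows by 0.0274 min⁻¹ of the charge. The inverse is 36.5 min. I call it the clearing time: how long the charge lasts on that line. The line leaves zero at a lag of 1.50 min.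

I turn the question round: what would leave much of the teal charge unturned? The teal flask holds more reagent than starting material, at 1.50 times the charge, so starting material is the limiting reagent. That leaves a sagging rate, but the asked time holds 1.71 clearing times. The mean rate would have to drop under 58.4 % of the line's just to stop the line finishing.

So I solve both ends and join them. I end the line at the last green reading, 38.5 % of the charge. After it I take a first-order tail that meets the line in rate, with constant 0.0446 min⁻¹. That leaves 7.22 % at 64 min, so I commit to 92.8 %. The violet slope, 0.0216 min⁻¹ of its charge, gives an order of 0.334 across the two reagent charges, a wider span than the one asked.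

The forecast differs from both my figures, giving 0.4 and 83 %, with the words “both runs sag in the last interval, hinting at catalyst loss or product inhibition”.

The flask gives an order of 0.40 round the green charge and, in the teal run, 91.3 %, which is 1.5 percentage points under my share.

    starting material → intermediate (0.3048 min⁻¹)
    intermediate + reagent → target (1.704 M⁻¹ min⁻¹)
    intermediate → side product (0.02124 min⁻¹)
    2 starting material ⇌ idle substrate dimer, settled at all times (200.0 M⁻¹)

Starting material passed into intermediate from the first minute, and while intermediate rose through the lag, target followed it by the step with reagent. At 64 min in the teal flask, 8.70 % of the charge stood in forms other than target. The clearing time puts the green mark of half the charge at 19.8 min, and the run reaches it at 20.9 min. The same reckoning for the violet run, where reagent is the limiting reagent, gives 25.6 min, and the run reaches it at 29.9 min, with reagent left at 23.3 % of the charge.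

The numbers in the tables are calculated on assumed constants; the scatter is artificial.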